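The pentasubstituted benzene ring of the indane is built in one step. In indane numbering, the C5 chloroethyl and C6 acyloxymethyl arms are tied back into an isochroman ether ring, which turns C4–C7 into a propargyl homopropargyl ether 1,7-diyne (CH2OAc on C4, H on C7) and leaves C3a–C7a with its gem-dimethyl ring as symmetric 4,4-dimethylcyclopentene. A Cp*RuCl(cod)-catalysed [2+2+2] cycloaddition forms C5–C6, C4–C3a and C7–C7a together, closing the dihydropyran and the cis-fused cyclohexa-1,3-diene; DDQ then aromatises it. The ether CH2 at C6 is later oxidised to a lactone, whose opening delivers the chloroethyl arm and keeps C6 distinct from C4.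

Key step: step 4

Remark: the target is achiral, so the two stereocentres made in step 4 are transient; atom labels C1–C7a follow the indane numbering of the target, and compounds 2 and 8 are taken as purchasable.
Remark: a benzylic acetate is itself a benzyl ester and is not expected to outlast hot SOCl2/ZnCl2, so step 7 is planned to turn it into the benzylic chloride and step 9 puts the acetate back; any material in which the acetate survives reaches the same target through steps 7 to 9.

Step 1
Reactants: 1 but-3-yn-1-ol; 2 3-bromo-1-(trimethylsilyl)prop-1-yne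
Product: 3 [3-(but-3-yn-1-yloxy)prop-1-yn-1-yl]trimethylsilane
Conditions: NaH (1.1 equiv), THF, 0 °C; then 2, Bu4NI (5 mol%), 0 °C → rt
Reagents that add atoms: none
Why: Williamson ether synthesis in which NaH in THF removes only the O–H proton and the alkoxide displaces the primary propargylic bromide by SN2, the silyl cap marking the propargyl-ether alkyne so that only the butynyl C–H is free for metalation in step 2.

Step 2
Reactants: 3 [3-(but-3-yn-1-yloxy)prop-1-yn-1-yl]trimethylsilane; 4 formaldehyde (as dry paraformaldehyde)
Product: 6 5-(prop-2-yn-1-yloxy)pent-2-yn-1-ol, via silyl-capped diynol 5 (not isolated)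
Conditions: n-BuLi (1.05 equiv), THF, −78 °C; (CH2O)n (2 equiv), −78 °C → rt; then MeOH, K2CO3 (0.3 equiv), rt
Reagents that add atoms: none
Why: Addition of the lithium acetylide of the only terminal alkyne to formaldehyde (hydroxymethylation), followed in the same flask by methoxide-induced protodesilylation of the C(sp)–Si bond, both routine for terminal and trimethylsilyl alkynes.

Step 3
Reactants: 6 5-(prop-2-yn-1-yloxy)pent-2-yn-1-ol
Product: 7 5-(prop-2-yn-1-yloxy)pent-2-yn-1-yl acetate
Conditions: Ac2O (1.3 equiv), Et3N, DMAP (5 mol%), CH2Cl2, 0 °C → rt
Reagents that add atoms: acetic anhydride, CC(=O)OC(C)=O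
Why: DMAP-catalysed acetylation of a primary propargylic alcohol, the acetate being chosen because it tolerates the ruthenium catalyst and deactivates its own CH2 towards DDQ and chromium oxidants in steps 5 and 6.

Step 4
Reactants: 7 5-(prop-2-yn-1-yloxy)pent-2-yn-1-yl acetate; 8 4,4-dimethylcyclopentene
Product: 9 rac-[(5aR,8aR)-7,7-dimethyl-1,3,4,5a,6,7,8,8a-octahydrocyclopenta[g]isochromen-5-yl]methyl acetate (cyclohexa-1,3-diene cis-fused to the gem-dimethylcyclopentane, 5a-H and 8a-H on the same face; CH2OAc on the diene carbon next to the ring fusion, dihydropyran fused across the other two diene carbons)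
Conditions: Cp*RuCl(cod) (10 mol%), 8 (20 equiv), ClCH2CH2Cl, 60 °C, 7 added by syringe pump over 10 h, Ar
Reagents that add atoms: none
Why: This is a [2+2+2] cycloaddition of an α,ω-diyne with an alkene: the two alkynes of 7 couple oxidatively on the Cp*RuCl fragment to a ruthenacyclopentadiene (bond C5–C6), 8 coordinates and inserts into a Ru–C bond, and reductive elimination closes the carbocycle (bonds C4–C3a and C7–C7a). The closest known reaction is the Cp*RuCl(cod)-catalysed cycloaddition of 1,6- and 1,7-diynes with cyclic alkenes to bicyclic cyclohexa-1,3-dienes; the alkene used here has neither ring strain nor a coordinating heteroatom, so its insertion is expected to be the slow event. The dihydropyran ring closes by metallacycle formation across the four-atom CH2–O–CH2–CH2 tether, which fixes which alkyne carbons join, and the cyclohexadiene ring closes by insertion and reductive elimination with all six ring carbons held on ruthenium. C3a and C7a are created together by syn addition to one face of the cyclopentene, which can only give the cis ring fusion; no chiral element is present, so 9 should be racemic, and both centres vanish in step 5. The selectivity needed is chemoselectivity for cross-cycloaddition over dimerisation and trimerisation of 7, favoured by keeping 7 dilute in a large excess of 8; regiochemistry does not arise because 8 has a mirror plane through C2 that exchanges its two alkene carbons.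

Step 5
Reactants: 9 rac-cis cyclohexadiene acetate
Product: 10 (7,7-dimethyl-1,3,4,6,7,8-hexahydrocyclopenta[g]isochromen-5-yl)methyl acetate
Conditions: DDQ (1.05 equiv), toluene, 0 °C → rt
Reagents that add atoms: none
Why: Dehydrogenative aromatisation with DDQ (hydride abstraction from an allylic ring-fusion C–H to a cyclohexadienyl cation, then proton loss) is fast for cyclohexa-1,3-dienes, erases both stereocentres, and with only a slight excess of oxidant should leave the slower-reacting isochroman O–CH2 and the acetate untouched.

Step 6
Reactants: 10 (7,7-dimethyl-1,3,4,6,7,8-hexahydrocyclopenta[g]isochromen-5-yl)methyl acetate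
Product: 11 (7,7-dimethyl-1-oxo-1,3,4,6,7,8-hexahydrocyclopenta[g]isochromen-5-yl)methyl acetate
Conditions: pyridinium chlorochromate (C5H5NH)[CrO3Cl] (4 equiv), Celite, CH2Cl2, 40 °C
Reagents that add atoms: pyridinium chlorochromate, [O-][Cr](=O)(=O)Cl.c1cc[nH+]cc1
Why: Benzylic ether oxidation by hexavalent chromium converts the isochroman O–CH2–Ar group into the lactone carbonyl because this is the only C–H site that is both benzylic and α to an ether oxygen, while the acetoxymethyl CH2 is deactivated by its acyl group and the other benzylic CH2 groups need harsher conditions.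

Step 7
Reactants: 11 (7,7-dimethyl-1-oxo-1,3,4,6,7,8-hexahydrocyclopenta[g]isochromen-5-yl)methyl acetate
Product: 13 [4-(chloromethyl)-5-(2-chloroethyl)-2,2-dimethyl-2,3-dihydro-1H-inden-6-yl]methanol, via trichloro acyl chloride 12 (not isolated)
Conditions: SOCl2 (neat), ZnCl2 (0.2 equiv), 75 °C; evaporate (CH2Cl2 chase); then NaBH4 (3 equiv), THF–DMF (10:1), −20 → 0 °C
Reagents that add atoms: thionyl chloride, O=S(Cl)Cl
Why: ZnCl2-assisted alkyl–oxygen chlorinolysis with SOCl2 is the standard way from a lactone to an ω-chloroalkanoyl chloride (chloride attacks the O–CH2CH2 carbon by SN2 and the zinc carboxylate is chlorinated), the more easily ionised benzylic acetate should give the benzylic chloride under the same conditions, and NaBH4 at low temperature then reduces only the acyl chloride to the primary alcohol and leaves both alkyl chlorides alone.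

Step 8
Reactants: 13 [4-(chloromethyl)-5-(2-chloroethyl)-2,2-dimethyl-2,3-dihydro-1H-inden-6-yl]methanol
Product: 14 [4-(chloromethyl)-5-(2-chloroethyl)-2,2-dimethyl-2,3-dihydro-1H-inden-6-yl]methyl butanoate
Conditions: (PrCO)2O (1.3 equiv), i-Pr2NEt, DMAP (5 mol%), CH2Cl2, 0 °C
Reagents that add atoms: butanoic anhydride, CCCC(=O)OC(=O)CCC
Why: DMAP-catalysed acylation of the primary benzylic alcohol with the anhydride under a non-nucleophilic base at 0 °C should be much faster than closure of the hydroxyl onto the chloroethyl arm or attack of the base on the benzylic chloride.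

Step 9
Reactants: 14 [4-(chloromethyl)-5-(2-chloroethyl)-2,2-dimethyl-2,3-dihydro-1H-inden-6-yl]methyl butanoate
Product: 15 [4-(acetoxymethyl)-5-(2-chloroethyl)-2,2-dimethyl-2,3-dihydro-1H-inden-6-yl]methyl butanoate (CNP0321917.0)
Conditions: KOAc (2 equiv), 18-crown-6 (10 mol%), DMF, 40 °C
Reagents that add atoms: potassium acetate, CC(=O)[O-].[K+]
Why: SN2 displacement by acetate in a dipolar aprotic solvent is selective for the benzylic chloride, which reacts far faster than the unactivated primary chloride of the chloroethyl arm, and acetate ion does not exchange with the butanoate ester.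

Compound list
1 | but-3-yn-1-ol | C#CCCO | starting material
2 | 3-bromo-1-(trimethylsilyl)prop-1-yne | C[Si](C)(C)C#CCBr | starting material
3 | [3-(but-3-yn-1-yloxy)prop-1-yn-1-yl]trimethylsilane | C#CCCOCC#C[Si](C)(C)C | intermediate
4 | formaldehyde (used as paraformaldehyde) | C=O | starting material
5 | 5-{[3-(trimethylsilyl)prop-2-yn-1-yl]oxy}pent-2-yn-1-ol (present as its lithium alkoxide, not isolated) | OCC#CCCOCC#C[Si](C)(C)C | intermediate
6 | 5-(prop-2-yn-1-yloxy)pent-2-yn-1-ol | OCC#CCCOCC#C | intermediate
7 | 5-(prop-2-yn-1-yloxy)pent-2-yn-1-yl acetate | C#CCOCCC#CCOC(C)=O | intermediate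
8 | 4,4-dimethylcyclopentene | CC1(C)CC=CC1 | starting material
9 | rac-[(5aR,8aR)-7,7-dimethyl-1,3,4,5a,6,7,8,8a-octahydrocyclopenta[g]isochromen-5-yl]methyl acetate, cis ring fusion (one enantiomer drawn) | CC(=O)OCC1=C2CCOCC2=C[C@H]3CC(C)(C)C[C@@H]13 | intermediate
10 | (7,7-dimethyl-1,3,4,6,7,8-hexahydrocyclopenta[g]isochromen-5-yl)methyl acetate | CC(=O)OCc1c2CCOCc2cc2CC(C)(C)Cc12 | intermediate
11 | (7,7-dimethyl-1-oxo-1,3,4,6,7,8-hexahydrocyclopenta[g]isochromen-5-yl)methyl acetate | CC(=O)OCc1c2CCOC(=O)c2cc2CC(C)(C)Cc12 | intermediate
12 | 4-(chloromethyl)-5-(2-chloroethyl)-2,2-dimethyl-2,3-dihydro-1H-indene-6-carbonyl chloride (not isolated) | O=C(Cl)c1cc2CC(C)(C)Cc2c(CCl)c1CCCl | intermediate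
13 | [4-(chloromethyl)-5-(2-chloroethyl)-2,2-dimethyl-2,3-dihydro-1H-inden-6-yl]methanol | OCc1cc2CC(C)(C)Cc2c(CCl)c1CCCl | intermediate
14 | [4-(chloromethyl)-5-(2-chloroethyl)-2,2-dimethyl-2,3-dihydro-1H-inden-6-yl]methyl butanoate | CCCC(=O)OCc1cc2CC(C)(C)Cc2c(CCl)c1CCCl | intermediate
15 | [4-(acetoxymethyl)-5-(2-chloroethyl)-2,2-dimethyl-2,3-dihydro-1H-inden-6-yl]methyl butanoate | CCCC(=O)OCc1cc2c(c(COC(C)=O)c1CCCl)CC(C)(C)C2 | target

Total step count: 9. Longest linear sequence: 9 steps (1 to 15).

Steps most likely to fail

Step 4. The unactivated alkene may insert too slowly, so that the metallacycle is consumed by further diyne (dimers and trimers of 7) and catalyst turnover stops. The fallback sets out from 7 and 8 and comes back at 9. It replaces catalytic turnover by a stoichiometric cobalt template: CpCo(CO)2 (1.1 equiv) is irradiated at reflux in 8 as solvent while 7 is added slowly, so that each cobaltacyclopentadiene meets only alkene. The product is held as the air-stable cyclopentadienylcobalt η4-diene complex F1, which is purified by chromatography. Oxidative demetallation with CuCl2·2H2O and Et3N in MeCN at 0 °C should then release 9; any 10 formed by over-oxidation is equally useful for step 6. Both operations are known for cobalt-mediated diyne–alkene cocyclisations.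

Step 7. The lactone opening may stall under conditions where benzylic cations formed from the acetate already undergo side reactions, and the chloroethyl benzyl alkoxide formed on reduction may re-close to an isochroman. The fallback sets out from 11 and comes back at 14. It avoids both the Lewis acid and the basic hydride: HBr in AcOH at 70 °C should open the lactone and exchange the acetate to give the tribromo acid F2. BH3·THF then reduces the free carboxylic acid without generating an alkoxide, giving the bromo alcohol F3, which is acylated as in step 8 to the dibromo butanoate F4. Halide exchange with excess LiCl in DMF at 50 °C converts both bromides to chlorides and delivers 14.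

Step 6. The chromium oxidant may show poor site selectivity, attacking the indane benzylic CH2 groups or over-oxidising the ring system. The fallback sets out from 10 and comes back at 11. It uses hydride abstraction, which only the ether-stabilised position can support: DDQ (1.2 equiv) in CH2Cl2–H2O at rt should give the lactol F5 by water capture of the oxocarbenium ion. Oxidation of the lactol with catalytic TEMPO and PhI(OAc)2 in CH2Cl2 then gives 11.

Further compounds
F1 | step 4 | (η5-cyclopentadienyl)cobalt η4-complex of diene 9, CpCo(C17H24O3) (metal–ligand bonding not encoded; face of complexation not controlled) | CC(=O)OCC1=C2CCOCC2=C[C@H]3CC(C)(C)C[C@@H]13.[Co+].[cH-]1cccc1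
F2 | step 7 | 4-(bromomethyl)-5-(2-bromoethyl)-2,2-dimethyl-2,3-dihydro-1H-indene-6-carboxylic acid | OC(=O)c1cc2CC(C)(C)Cc2c(CBr)c1CCBr
F3 | step 7 | [4-(bromomethyl)-5-(2-bromoethyl)-2,2-dimethyl-2,3-dihydro-1H-inden-6-yl]methanol | OCc1cc2CC(C)(C)Cc2c(CBr)c1CCBr
F4 | step 7 | [4-(bromomethyl)-5-(2-bromoethyl)-2,2-dimethyl-2,3-dihydro-1H-inden-6-yl]methyl butanoate | CCCC(=O)OCc1cc2CC(C)(C)Cc2c(CBr)c1CCBr
F5 | step 6 | (1-hydroxy-7,7-dimethyl-1,3,4,6,7,8-hexahydrocyclopenta[g]isochromen-5-yl)methyl acetate (racemic hemiacetal) | CC(=O)OCc1c2CCOC(O)c2cc2CC(C)(C)Cc12
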